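The geranyl chain is disconnected between its allylic CH2 and its vinylic CH. That CH2 hangs on the quaternary carbon shared by ring A (cyclohexene) and ring D (cyclohexenone), β to the ring D ketone: a ketone homoenolate that has no β-hydrogen. The precursor is therefore the geranyl-free tetracycle with this CH2 tied to the ketone carbon as a temporary cyclopropanol, installed by alkoxide-directed cyclopropanation, which sets the quaternary centre. Palladium-catalysed ring-opening cross-coupling with (E)-1-iodo-2,6-dimethylhepta-1,5-diene then breaks the temporary bond, forms the CH2–CH= bond, restores the ketone and gives the unprotected target. The tetracycle comes from an asymmetric quinone Diels–Alder reaction with (E)-β-ocimene and a Prins cyclisation.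

Key step: step 9

Remark on ring labels: ring A = cyclohexene, ring B = cyclopentane, ring C = five-membered cyclic enol ether, ring D = cyclohexenone. "Bottom face" is the face of ring D that carries the two tertiary hydroxyls; "top face" is the opposite one. PMB = 4-methoxybenzyl.

Remark on assumptions: (E)-β-ocimene is taken as commercially available in geometrically pure form. The BINOL ligand in step 6 is used as the enantiomer that delivers the drawn adduct.

**Route**

Step 1
Reactants: 1 6-methylhept-5-en-2-one
Product: 3 6-methylhept-5-en-1-yne, via enol phosphate 2 (not isolated)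
Conditions: LiN(iPr)2 (1.1 equiv), THF, −78 °C; ClP(O)(OEt)2; then LiN(iPr)2 (2.3 equiv), −78 °C → rt; H2O
Reagents that add atoms: none
Why: Kinetic deprotonation at the methyl group, O-phosphorylation and base-induced elimination of diethyl phosphate from the terminal enol phosphate (methyl ketone to terminal alkyne protocol) should give the alkyne without touching the remote trisubstituted alkene.

Step 2
Reactants: 3 6-methylhept-5-en-1-yne
Product: 5 (E)-1-iodo-2,6-dimethylhepta-1,5-diene, via alkenylalane 4 (not isolated)
Conditions: AlMe3 (2 equiv), Cp2ZrCl2 (25 mol%), CH2Cl2, 0 °C → rt; then I2, THF, −30 → 0 °C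
Reagents that add atoms: trimethylaluminium, C[Al](C)C; iodine, II
Why: Zirconium-catalysed Negishi carboalumination adds methyl and aluminium syn across the terminal alkyne with methyl on the internal carbon, and iododealumination with retention fixes the E trisubstituted alkene.

Step 3
Reactants: 6 phloroglucinol; 7 prenyl bromide
Product: 8 2-(3-methylbut-2-en-1-yl)benzene-1,3,5-triol
Conditions: aq KOH (10%), 0 °C → rt, phloroglucinol in threefold excess
Reagents that add atoms: none
Why: In water the phloroglucinolate reacts as a carbon nucleophile (C-alkylation of an ambident phenolate), and the excess of phloroglucinol should suppress polyalkylation so that the mono-C-prenyl triol is the main product.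

Step 4
Reactants: 8 2-(3-methylbut-2-en-1-yl)benzene-1,3,5-triol
Product: 9 3,5-bis[(4-methoxybenzyl)oxy]-2-(3-methylbut-2-en-1-yl)phenol
Conditions: 4-methoxybenzyl chloride (2.05 equiv), K2CO3, DMF, 0 °C → rt
Reagents that add atoms: 4-methoxybenzyl chloride, COc1ccc(CCl)cc1
Why: Williamson etherification in a dipolar aprotic solvent is O-selective, should take the unhindered hydroxyl para to the prenyl group first and then one of the two equivalent hydroxyls beside it, and with two equivalents of halide the bis-ether should be the main product and separable from mono- and tris-ethers.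

Step 5
Reactants: 9 3,5-bis[(4-methoxybenzyl)oxy]-2-(3-methylbut-2-en-1-yl)phenol
Product: 10 2,6-bis[(4-methoxybenzyl)oxy]-3-(3-methylbut-2-en-1-yl)cyclohexa-2,5-diene-1,4-dione
Conditions: (KSO3)2NO (2.5 equiv), KH2PO4 buffer, H2O/acetone, 0 °C → rt
Reagents that add atoms: potassium nitrosodisulfonate, [K+].[K+].[O-]S(=O)(=O)N([O])S(=O)(=O)[O-]
Why: In this Teuber oxidation the phenoxyl radical is captured at its free para position by a second nitrosodisulfonate radical, which delivers the new carbonyl oxygen, while the benzyl ethers and the trisubstituted alkene should be inert to this mild one-electron oxidant.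

Step 6
Reactants: 10 bis-PMB prenylquinone; 11 (E)-β-ocimene
Product: 12 cis-fused Diels–Alder adduct
Conditions: (BINOL)TiCl2 (30 mol%, enantiomer giving 12, preformed, free of molecular sieves), diene in threefold excess, toluene, −40 → 0 °C
Reagents that add atoms: none
Why: In this chiral-Lewis-acid-catalysed endo Diels–Alder reaction, tetravalent titanium chelated between the quinone carbonyl flanked by the two ethers and one ether oxygen makes the hydrogen-bearing carbon of the only trisubstituted quinone alkene the electrophilic β-position, so the CH2 terminus of the diene should bond there and the substituted terminus to the ether-bearing carbon, the endo transition state places the hydrogen of the new CH(CH2CH=CMe2) centre cis to the angular ether, and the BINOL ligand selects the alkene face and thereby the absolute configuration of the three new stereocentres.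

Step 7
Reactants: 12 cis-fused Diels–Alder adduct
Product: 14 geranyl-free tetracyclic diol ketone, via mono-PMB tetracycle 13 (not isolated)
Conditions: SnCl4 (2.2 equiv), anisole (10 equiv), 2,6-di-tert-butyl-4-methylpyridine, CH2Cl2, −78 → −30 °C
Reagents that add atoms: none
Why: Chelated tin tetrachloride activates the ketone flanked by the two ether-bearing carbons for a Prins cyclisation by the pendant trisubstituted alkene, which can reach it only from the top face, the tertiary cation is captured by the enol ether oxygen with loss of its 4-methoxybenzyl cation to anisole, and the same Lewis acid ionises the remaining tertiary PMB ether, so rings B and C, the cis-diol and the two new stereocentres (cis ring fusions enforced by the short tether) should arise in one operation.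

Step 8
Reactants: 14 geranyl-free tetracyclic diol ketone
Product: 15 ring D cyclopropanol
Conditions: LiN(iPr)2 (3.3 equiv), THF, −78 °C; then CH2I2 (3 equiv), Sm powder (activated with HgCl2), −78 °C → rt; pH 7 buffer
Reagents that add atoms: diiodomethane, ICI
Why: In this alkoxide-directed samarium carbenoid cyclopropanation of a lithium enolate, the cross-conjugated dienolate formed at the only enolisable position is most nucleophilic at the ring-fusion carbon, the neighbouring tertiary alkoxide should deliver the carbenoid to its own bottom face so that the new CH2 ends cis to that oxygen and ring A becomes cis-fused, and unactivated trisubstituted alkenes do not react with samarium carbenoids.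

Step 9
Reactants: 15 ring D cyclopropanol; 5 (E)-1-iodo-2,6-dimethylhepta-1,5-diene
Product: 16 target (CNP0323114.1)
Conditions: Pd(OAc)2 (10 mol%), XPhos (20 mol%), Cs2CO3 (2 equiv), alkenyl iodide in 1.5-fold excess, toluene, 60 °C
Reagents that add atoms: none
Why: Oxidative addition of zerovalent palladium to the alkenyl iodide with retention of the E geometry, exchange of iodide for the cyclopropanol oxygen and strain-driven β-carbon elimination that breaks the bond between the carbinol carbon and the cyclopropane CH2 should give a palladium homoenolate (ring D ketone restored, CH2–Pd(alkenyl) on the quaternary fusion carbon), and reductive elimination then forms the CH2–CH= bond. The closest known reaction types are the palladium-catalysed ring-opening cross-coupling of cyclopropanols with aryl and alkenyl halides and the Negishi coupling of zinc homoenolates with alkenyl halides. No ring is closed; the temporary three-membered ring is opened by β-carbon elimination at the palladium alkoxide. No stereocentre is formed: the quaternary centre was set in step 8 and none of its bonds is broken, and the alkene geometry is carried over from the iodide. The step needs cleavage of the CH2–C(OH) bond in preference to the bond to the quaternary carbon, which palladium secures by moving to the less substituted carbon, and coupling in preference to β-hydride elimination, which the hydrogen-free quaternary carbon rules out. The two other tertiary alcohols are unstrained and should not undergo β-carbon elimination at this temperature.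

**Compound list**

1 | 6-methylhept-5-en-2-one | CC(=O)CCC=C(C)C | starting material
2 | enol phosphate, diethyl 6-methylhepta-1,5-dien-2-yl phosphate | C=C(CCC=C(C)C)OP(=O)(OCC)OCC | intermediate
3 | 6-methylhept-5-en-1-yne | C#CCCC=C(C)C | intermediate
4 | alkenylalane, (E)-(2,6-dimethylhepta-1,5-dien-1-yl)dimethylalane | CC(C)=CCC/C(C)=C/[Al](C)C | intermediate
5 | (E)-1-iodo-2,6-dimethylhepta-1,5-diene | CC(C)=CCC/C(C)=C/I | intermediate
6 | phloroglucinol (benzene-1,3,5-triol) | Oc1cc(O)cc(O)c1 | starting material
7 | prenyl bromide (1-bromo-3-methylbut-2-ene) | CC(C)=CCBr | starting material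
8 | 2-(3-methylbut-2-en-1-yl)benzene-1,3,5-triol | CC(C)=CCc1c(O)cc(O)cc1O | intermediate
9 | 3,5-bis[(4-methoxybenzyl)oxy]-2-(3-methylbut-2-en-1-yl)phenol | CC(C)=CCc1c(O)cc(OCc2ccc(OC)cc2)cc1OCc1ccc(OC)cc1 | intermediate
10 | bis-PMB prenylquinone, 2,6-bis[(4-methoxybenzyl)oxy]-3-(3-methylbut-2-en-1-yl)cyclohexa-2,5-diene-1,4-dione | CC(C)=CCC1=C(OCc2ccc(OC)cc2)C(=O)C(OCc2ccc(OC)cc2)=CC1=O | intermediate
11 | (E)-β-ocimene, (3E)-3,7-dimethylocta-1,3,6-triene | C=C/C(C)=C/CC=C(C)C | starting material
12 | cis-fused Diels–Alder adduct, 2,8a-bis[(4-methoxybenzyl)oxy]-7-methyl-3,8-bis(3-methylbut-2-en-1-yl)-4a,5,8,8a-tetrahydronaphthalene-1,4-dione, 4a-H, 8a-OPMB and 8-H mutually cis | [C@H]12CC=C(C)[C@H](CC=C(C)C)[C@]2(OCc3ccc(OC)cc3)C(=O)C(OCc3ccc(OC)cc3)=C(CC=C(C)C)C1=O | intermediate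
13 | mono-PMB tetracycle: compound 14 with a 4-methoxybenzyl ether on the tertiary oxygen next to the ring A/D fusion carbon | [C@H]12CC=C(C)[C@@H]3C[C@@H]4C(C)(C)OC(=C(CC=C(C)C)C1=O)[C@]4(O)[C@@]32OCc5ccc(OC)cc5 | intermediate
14 | geranyl-free tetracyclic diol ketone: the target with H in place of geranyl, this H cis to the neighbouring tertiary OH | [C@H]12CC=C(C)[C@@H]3C[C@@H]4C(C)(C)OC(=C(CC=C(C)C)C1=O)[C@]4(O)[C@@]32O | intermediate
15 | ring D cyclopropanol: CH2 bridging the ring A/D fusion carbon and the former ketone carbon on the bottom face, cyclopropanol OH on the top face | C1[C@]23CC=C(C)[C@@H]4C[C@@H]5C(C)(C)OC(=C(CC=C(C)C)[C@@]12O)[C@]5(O)[C@@]43O | intermediate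
16 | target CNP0323114.1 | CC(C)=CCC/C(C)=C/C[C@]12CC=C(C)[C@@H]3C[C@@H]4C(C)(C)OC(=C(CC=C(C)C)C1=O)[C@]4(O)[C@@]32O | target

**Step count**

Total: 9 steps. Longest linear sequence: 7 steps (steps 3 to 9, from phloroglucinol); steps 1 and 2 make the iodide 5 for the convergent last step.

**Steps most likely to fail, with fallbacks**

Risk at step 6: the ether-bearing quinone alkene is a weak dienophile, so catalyst turnover may stall; the Lewis acid may ionise a PMB ether; and facial or regiochemical control may be incomplete. The fallback sets out from 10 and gives up catalyst control. An uncatalysed thermal cycloaddition with 11 (toluene, 90 °C, BHT) should follow the same regiochemistry, because the carbonyl flanked by the two ethers is the stronger acceptor while the other is tied up as a doubly vinylogous ester. It would give 12 as a racemate, that is, together with its mirror image ent-12 F1. The racemate is taken through the conditions of step 7, where the mirror-image mono-PMB tetracycle ent-13 F2 forms alongside 13 and is not isolated. The resulting racemic diol, 14 together with its mirror image ent-14 F3, is resolved by preparative chromatography on a chiral stationary phase. The fallback returns to the route at 14.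

Risk at step 8: the lithium β-alkoxide of the ketone may open by retro-aldol cleavage before enolisation is complete, deprotonation of the hindered ring-fusion methine may stall, or the heterogeneous samarium carbenoid may be quenched before it transfers its methylene. The fallback sets out from 14, avoids anionic intermediates and lets a free hydroxyl steer a zinc carbenoid.
- Soft enolisation of the vinylogous ester carbonyl with TBSOTf (1.05 equiv) and Et3N (CH2Cl2, −78 °C) should give the silyl dienol ether diol F4. The hindered tertiary alcohols silylate far more slowly under these conditions.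
- Furukawa cyclopropanation (Et2Zn, CH2I2, CH2Cl2, 0 °C) should take the siloxy alkene, the nucleophilic terminus of the 1-alkoxy-3-siloxy-1,3-diene. The zinc alkoxide of the allylic tertiary hydroxyl next to the ring-fusion carbon should deliver the methylene to the bottom face. This gives the O-silyl cyclopropanol F5.
- Desilylation with Bu4NF buffered with acetic acid (THF, 0 °C) returns to the route at 15.

Risk at step 9: the homoenolate may be protonated to the C-methyl ketone, β-carbon elimination may go toward the quaternary carbon, the alkenyl-substituted cyclopropanol may rearrange, or reductive elimination at the neopentyl-type palladium alkyl may be slow. The fallback sets out from 14, bypasses 15 and uses an open-chain electrophile.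
- Aldol hydroxymethylation (LiN(iPr)2, 3.3 equiv, then gaseous formaldehyde, −78 °C) on the face of the neighbouring alkoxide should give the hydroxymethyl ketone F6.
- Appel iodination of its primary hydroxyl (I2, PPh3, imidazole) gives the iodomethyl ketone F7.
- Nickel-catalysed reductive cross-electrophile coupling of the iodomethyl ketone with 5 (NiBr2(dme), 4,4'-di-tert-butyl-2,2'-bipyridine, Mn powder, DMA) forms the same CH2–CH= bond and returns to the route at 16.

Further compounds
F1 | step 6 | ent-12 (enantiomer of 12) | [C@@H]12CC=C(C)[C@@H](CC=C(C)C)[C@@]2(OCc3ccc(OC)cc3)C(=O)C(OCc3ccc(OC)cc3)=C(CC=C(C)C)C1=O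
F2 | step 6 | ent-13 (enantiomer of 13) | [C@@H]12CC=C(C)[C@H]3C[C@H]4C(C)(C)OC(=C(CC=C(C)C)C1=O)[C@@]4(O)[C@]32OCc5ccc(OC)cc5
F3 | step 6 | ent-14 (enantiomer of 14) | [C@@H]12CC=C(C)[C@H]3C[C@H]4C(C)(C)OC(=C(CC=C(C)C)C1=O)[C@@]4(O)[C@]32O
F4 | step 8 | silyl dienol ether diol: tert-butyldimethylsilyl enol ether of 14 toward the ring A/D fusion carbon, both tertiary hydroxyls free | CC(C)(C)[Si](C)(C)OC1=C2CC=C(C)[C@@H]3C[C@@H]4C(C)(C)OC(=C1CC=C(C)C)[C@]4(O)[C@@]32O
F5 | step 8 | O-silyl cyclopropanol: 15 with a tert-butyldimethylsilyl ether on the cyclopropanol oxygen, both tertiary hydroxyls free | C1[C@]23CC=C(C)[C@@H]4C[C@@H]5C(C)(C)OC(=C(CC=C(C)C)[C@@]12O[Si](C)(C)C(C)(C)C)[C@]5(O)[C@@]43O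
F6 | step 9 | hydroxymethyl ketone: 14 with CH2OH on the ring A/D fusion carbon, cis to the neighbouring tertiary OH | OC[C@]12CC=C(C)[C@@H]3C[C@@H]4C(C)(C)OC(=C(CC=C(C)C)C1=O)[C@]4(O)[C@@]32O
F7 | step 9 | iodomethyl ketone: F6 with I in place of the primary OH | IC[C@]12CC=C(C)[C@@H]3C[C@@H]4C(C)(C)OC(=C(CC=C(C)C)C1=O)[C@]4(O)[C@@]32O
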